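## The problem

The target is a C37 nor-carotenoid built on one unbranched conjugated chain. Ring A (C1–C6, a 3-hydroxy-5,6-epoxy-trimethylcyclohexane) is joined through an E CH=CH link to the α-carbon of a γ-ylidenebutenolide. The lactone γ-carbon opens a pentaene that ends in a triple bond on the tetrasubstituted C5′=C6′ alkene of ring B (a 3′-hydroxy-trimethylcyclohexene). Chain carbons are counted here from the alkyne outward: chain C1 (methyl-bearing, bonded to the triple bond) through chain C8 (second methyl branch) to chain C10 (the lactone γ-carbon).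

No carbocycles are fused, so the work is chain construction. Five chain alkenes (C1=C2, C3=C4, C5=C6, C7=C8 all E; the exocyclic C9=C10 Z) and the E ring A vinylene must be made with defined geometry, two of them trisubstituted, in pieces that can be joined late.

There are four stereocentres: ring A C3 (S), C5 (R), C6 (S) and ring B C3′ (R). Both carbinol centres map onto C4 of (4R,6R)-actinol 1. Ring A C3 is homoallylic to the C5=C6 alkene and can bias its epoxidation but not dictate it, so C5 and C6 need reagent control. Ring B C3′ is remote and controls nothing.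

The tetrasubstituted vinyl epoxide rearranges to a furanoid oxide with acid, the enol lactone opens or isomerises with base and nucleophiles, the polyene is sensitive to light, oxygen and acid, and terminal 1,3-diyne intermediates polymerise on storage.

The feature that makes the key step possible is that chain C1 carries a methyl group and is bonded directly to the C≡C on ring B C6′. The E trisubstituted chain C1=C2 alkene is what syn addition of CH3 and a metal across the terminal triple bond of a ring B buta-1,3-diyne delivers, while the internal triple bond is shielded by the C1′ gem-dimethyl and C5′ methyl groups.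

## Retrosynthesis

**36 from 35.** The last operation cleaves the two O–Si bonds of bis(triethylsilyl) ether 35. Triethylsilyl ethers keep alkoxides out of the base-mediated union and come off with buffered fluoride, which should spare both the vinyl epoxide and the enol lactone. tert-Butyldimethylsilyl ethers would need more forcing fluoride on the finished polyene.

**35 from 20 and 33.** The chain C5=C6 double bond is cut by a Julia–Kocienski olefination between benzothiazolyl sulfone 20 (ring B, triple bond, chain C1–C5) and dienal 33 (ring A, lactone, chain C6–C10). This is the only chain alkene that is disubstituted, unbranched and central, so its Z isomer 34 can be equilibrated to E. A cut at C1=C2 or C7=C8 would demand a stereoselective trisubstituted olefination. The two halves are of similar size (C20 and C17). The forward reaction must add the sulfonyl anion to the aldehyde faster than base or anion attack the lactone.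

**20 from 16.** The C–S bond, two S–O bonds and the ring O–Si bond are removed in turn: 20 from hydroxy sulfone 19, sulfide 18 and diol 17, which comes from bis-silyl ether 16. These are functional-group changes on a robust dienyne. The only demand is that the primary allylic hydroxyl of 17 reacts before the hindered secondary one.

**16 from 9, 14 and 13 (key step).** The chain C1–CH3 bond and the chain C2–C3 bond are cut, leading to ring B diyne 9, trimethylaluminium 14 and E iodoalkene 13 by way of alkenylalane 15. The neighbouring cut, between the triple bond and chain C1, would need a separately made, stereodefined iodo-dienol. The cut chosen creates the methyl branch, the E geometry and a chain bond in one flask from a linear diyne. The forward reaction must choose the terminal over the internal triple bond, place methyl on the internal carbon, add syn, and couple with retention.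

**9 from 4 and 5.** The ring C6′–C(sp) bond is cut. Diyne 9 comes from silylated diyne 8, made by coupling enol triflate 4 with the diynylzinc reagent 7, itself from 1,4-bis(trimethylsilyl)buta-1,3-diyne 5 through lithium diynide 6. Addition of 6 to ketone 2 followed by dehydration is the neighbouring option, but it gives carbinol epimers whose elimination depends on their configuration. Triflate 4 comes from silyl ether 2 and actinol 1 through enolate 3, and only one enolate is possible.

**13 from 10.** The C–I bond is cut: hydrozirconation–iodination of silyl ether 11, from propargyl alcohol 10, through alkenylzirconium 12.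

**33 from 31 and 26.** Dienal 33 is the oxidation product of alcohol 32. In 32 the bond between the lactone α-carbon and the ring A vinylene is cut by a Stille coupling of bromobutenolide 31 with alkenylstannane 26. This neutral coupling is chosen over base-mediated alternatives because both partners are base-sensitive.

**31 from 28 and 29.** The lactone O–C10 bond and the bond between the lactone β-carbon side and chain C10 are cut. (E)-2,3-Dibromoacrylic acid 28, from propiolic acid 27, couples with commercial enynol 29 and the intermediate acid 30 lactonises. Enynol 29 already holds chain C6–C10 with the C7=C8 geometry. The forward reaction must couple at the β-bromide and close 5-exo.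

**26 from 4.** Stannane 26 comes from alkyne 25, aldehyde 24 and epoxy alcohol 23. The two epoxide C–O bonds are cut back to allylic alcohol 22, made from ester 21 and the same triflate 4 that serves ring B. The hydroxymethyl group of 22 is the handle for reagent-controlled epoxidation and then becomes the vinylene carbon.

## Roads not taken

Alternative 1: The cut takes out the lactone carbonyl carbon, so that lactone C2–C3 and C2–O1 are formed last. In the forward step the ring A (Z)-β-iodoenone A1 reacts with carbon monoxide under PdCl2(PPh3)2 (divalent palladium precatalyst, reduced in the flask to zerovalent palladium) and Et3N. The acylpalladium is captured by the enol oxygen and ylidenebutenolide A2 results.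
- Merits: the ring and the Z exocyclic alkene are formed together, ring A is already in place, and no organotin reagent is needed. In the last respect it is better than the chosen plan, which uses a stannane in step 20.
- Weak points: A1 is a trisubstituted Z iodoalkene flanked by a vinyl epoxide and a β,γ-unsaturated ketone whose skipped alkene can slip into conjugation, and it has no short preparation. Carbonylation also holds zerovalent palladium at the vinyl epoxide for longer and at higher temperature than a room-temperature coupling.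
- Comparison: this road solves only the lactone and leaves the methyl-branched enyne end of the chain open. The chosen plan sets against its tin-free merit a lactone assembled from two commercial pieces in two steps (27 and 29 to 31) under neutral conditions.

Alternative 2: The cut is the two C–O bonds of the oxirane. In the forward step Ti(OiPr)4 (tetravalent titanium), the matching diethyl tartrate and tert-butyl hydroperoxide transfer oxygen to allylic alcohol A3 and give anti epoxy alcohol A4.
- Merits: both quaternary stereocentres are set in one reagent-controlled step whose face is predictable. In stereochemical certainty it is better than any carbon–carbon bond-forming step of the chosen plan.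
- Weak points: it needs the hydroxymethyl handle, which must then be oxidised and homologated, and it says nothing about the polyene, the lactone or the alkyne.
- Comparison: this is not a competitor but a component. The chosen plan uses the same reaction in step 14 on the triethylsilyl analogue 22, so its merit is kept. As the defining step of a plan it leaves the chain problem untouched, which is where the methylalumination supplies two skeletal bonds and a defined trisubstituted alkene.

Alternative 3: The cut is the second π bond of the triple bond (C7′≡C8′ in carotenoid numbering) together with the C5′=C6′ π bond. They are traced to tertiary allenic carbinol A5, which is sulfonylated with methanesulfonic anhydride and a hindered amine and eliminated in a 1,4 sense to give A6. A6 is the same compound as 35.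
- Merits: it follows the likely biogenesis, one late intermediate could serve both the allenic and the acetylenic pigments, and it avoids terminal diynes and organoaluminium reagents. Here it is as good as or better than the chosen plan.
- Weak points: a stereocentre at C5′ and an allene axis are built only to be destroyed. The elimination can also lose a C4′ or methyl hydrogen, or ionise to a delocalised cation, and it would be run on the complete polyene with the acid-labile epoxide and the enol lactone present. The allenic ring B fragment is also longer to make than diyne 9.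
- Comparison: the chosen plan sets against its divergence a triple bond that is present from commercial butadiyne 5 and never has to be created, and a key step that runs early on a robust C13 fragment.

Key step: step 7

Remark: the chain C5=C6 alkene formed in step 22 is assumed to arise Z-rich, as is usual for allylic benzothiazolyl sulfones with enals, and to equilibrate to E in the same operation; ZnCl2 in step 7 is used in substoichiometric amount.

## Route

Step 1
Reactants: 1 (4R,6R)-4-hydroxy-2,2,6-trimethylcyclohexanone (actinol)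
Product: 2 (4R,6R)-2,2,6-trimethyl-4-(triethylsilyloxy)cyclohexanone
Conditions: Et3SiCl, imidazole, DMF, 0 °C to rt
Reagents that add atoms: chlorotriethylsilane, CC[Si](Cl)(CC)CC
Why: Silylation of a secondary alcohol with a silyl chloride and imidazole; the triethylsilyl ether survives the basic and organometallic steps ahead and no stereocentre is touched.

Step 2
Reactants: 2 (4R,6R)-2,2,6-trimethyl-4-(triethylsilyloxy)cyclohexanone
Product: 4 (R)-2,6,6-trimethyl-4-(triethylsilyloxy)cyclohex-1-en-1-yl trifluoromethanesulfonate, via lithium enolate 3 (not isolated)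
Conditions: LiN(iPr)2, THF, −78 to 0 °C; PhNTf2, −78 °C to rt
Reagents that add atoms: N-phenylbis(trifluoromethanesulfonimide), O=S(=O)(N(c1ccccc1)S(=O)(=O)C(F)(F)F)C(F)(F)F
Why: Enolate formation and O-triflation; only C6 carries an α-hydrogen (C2 is quaternary), so a single tetrasubstituted enol triflate can form, and the C6 stereocentre is erased on purpose.

Step 3
Reactants: 4 (R)-2,6,6-trimethyl-4-(triethylsilyloxy)cyclohex-1-en-1-yl trifluoromethanesulfonate; 5 1,4-bis(trimethylsilyl)buta-1,3-diyne
Product: 8 triethyl{[(R)-3,5,5-trimethyl-4-(4-(trimethylsilyl)buta-1,3-diyn-1-yl)cyclohex-3-en-1-yl]oxy}silane, via lithium diynide 6 (not isolated), via diynylzinc chloride 7 (not isolated)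
Conditions: 5, MeLi·LiBr, THF, 0 °C to rt; ZnCl2, 0 °C; then 4, Pd(PPh3)4 (zerovalent palladium), THF, 50 °C
Reagents that add atoms: none
Why: Negishi alkynylation of an enol triflate: methyllithium cleaves one C–Si bond of 5, zinc tames the diynyl anion and palladium joins it to ring C6′; the slim alkynyl partner can reach the tetrasubstituted carbon and C3′ is a spectator.

Step 4
Reactants: 8 triethyl{[(R)-3,5,5-trimethyl-4-(4-(trimethylsilyl)buta-1,3-diyn-1-yl)cyclohex-3-en-1-yl]oxy}silane
Product: 9 {[(R)-4-(buta-1,3-diyn-1-yl)-3,5,5-trimethylcyclohex-3-en-1-yl]oxy}triethylsilane (ring B diyne)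
Conditions: K2CO3 (cat.), MeOH/THF, 0 °C; dried and used at once
Reagents that add atoms: none
Why: Methoxide-mediated protiodesilylation of an alkynylsilane is fast and leaves the secondary O–Si bond intact; the terminal diyne is not stored because such compounds polymerise.

Step 5
Reactants: 10 prop-2-yn-1-ol (propargyl alcohol)
Product: 11 triethyl(prop-2-yn-1-yloxy)silane
Conditions: Et3SiCl, imidazole, CH2Cl2, 0 °C
Reagents that add atoms: chlorotriethylsilane, CC[Si](Cl)(CC)CC
Why: Silylation of a primary alcohol; the ether masks the hydroxyl from the zirconium hydride and from the alane of step 7.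

Step 6
Reactants: 11 triethyl(prop-2-yn-1-yloxy)silane
Product: 13 (E)-triethyl[(3-iodoprop-2-en-1-yl)oxy]silane, via alkenylzirconocene chloride 12 (not isolated)
Conditions: Cp2Zr(H)Cl, CH2Cl2, rt; I2, 0 °C
Reagents that add atoms: iodine, II
Why: Hydrozirconation–iodinolysis: syn addition of Zr–H puts zirconium on the terminal carbon and iodine replaces it with retention, so only the E iodoalkene forms.

Step 7
Reactants: 9 {[(R)-4-(buta-1,3-diyn-1-yl)-3,5,5-trimethylcyclohex-3-en-1-yl]oxy}triethylsilane; 14 trimethylaluminium; 13 (E)-triethyl[(3-iodoprop-2-en-1-yl)oxy]silane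
Product: 16 triethyl{[(R)-3,5,5-trimethyl-4-((3E,5E)-3-methyl-7-(triethylsilyloxy)hepta-3,5-dien-1-yn-1-yl)cyclohex-3-en-1-yl]oxy}silane, via alkenyldimethylalane 15 (not isolated)
Conditions: AlMe3, Cp2ZrCl2 (tetravalent zirconium, cat.), (CH2Cl)2, 0 °C to rt; excess AlMe3 evaporated; then 13, ZnCl2 (cat.), Pd(PPh3)4 (zerovalent palladium), THF, rt
Reagents that add atoms: none
Why: Zirconium-catalysed methylalumination (alkyne carbometalation) with in situ zinc- and palladium-mediated cross-coupling: Cp2ZrCl2 and AlMe3 form a bimetallic methylzirconium species that adds CH3 and metal syn across the terminal triple bond of 9, methyl to the internal carbon (chain C1) and metal to the terminal carbon (chain C2), and transmetalation leaves E alkenylalane 15. Zinc chloride shuttles the alkenyl group from aluminium to the alkenylpalladium iodide formed from 13, and reductive elimination makes the chain C2–C3 bond with retention at both alkenes. The closest known reaction type is the one-flask methylalumination and alkenyl–alkenyl coupling of terminal alkynes, conjugated enynes included; a 1,3-diyne differs only in the hybridisation of the spectator substituent. No ring closes and no stereocentre is created; C3′ is a spectator. The step needs terminal-over-internal alkyne selectivity, methyl at the internal carbon and syn addition. The first is secured by the ring, because the internal triple bond lies between the C1′ gem-dimethyl and C5′ methyl groups and would have to accept the bulky bimetallic reagent next to a quaternary centre. The second and third are intrinsic to the four-centre addition, which places the metal on the less hindered terminal carbon. Excess AlMe3 is removed before the coupling so that methyl transfer to 13 does not compete.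

Step 8
Reactants: 16 triethyl{[(R)-3,5,5-trimethyl-4-((3E,5E)-3-methyl-7-(triethylsilyloxy)hepta-3,5-dien-1-yn-1-yl)cyclohex-3-en-1-yl]oxy}silane
Product: 17 (2E,4E)-7-[(R)-4-hydroxy-2,6,6-trimethylcyclohex-1-en-1-yl]-5-methylhepta-2,4-dien-6-yn-1-ol
Conditions: pyridinium p-toluenesulfonate (cat.), MeOH, rt
Reagents that add atoms: none
Why: Acid-catalysed methanolysis removes both triethylsilyl ethers; the acid is too weak to ionise the primary dienylic alcohol, and removing both groups avoids any need for selective cleavage.

Step 9
Reactants: 17 (2E,4E)-7-[(R)-4-hydroxy-2,6,6-trimethylcyclohex-1-en-1-yl]-5-methylhepta-2,4-dien-6-yn-1-ol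
Product: 18 (R)-4-[(3E,5E)-7-(1,3-benzothiazol-2-ylsulfanyl)-3-methylhepta-3,5-dien-1-yn-1-yl]-3,5,5-trimethylcyclohex-3-en-1-ol
Conditions: 1,3-benzothiazole-2-thiol, PPh3, diisopropyl azodicarboxylate (1.05 equiv), THF, 0 °C
Reagents that add atoms: 1,3-benzothiazole-2-thiol, Sc1nc2ccccc2s1
Why: Mitsunobu thioetherification; the unhindered primary allylic hydroxyl is activated far faster than the secondary ring hydroxyl, and direct displacement at CH2 keeps the E,E diene in place.

Step 10
Reactants: 18 (R)-4-[(3E,5E)-7-(1,3-benzothiazol-2-ylsulfanyl)-3-methylhepta-3,5-dien-1-yn-1-yl]-3,5,5-trimethylcyclohex-3-en-1-ol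
Product: 19 (R)-4-[(3E,5E)-7-(1,3-benzothiazol-2-ylsulfonyl)-3-methylhepta-3,5-dien-1-yn-1-yl]-3,5,5-trimethylcyclohex-3-en-1-ol
Conditions: (NH4)6Mo7O24·4H2O (cat.), 30% H2O2, EtOH, 0 °C to rt
Reagents that add atoms: hydrogen peroxide, OO
Why: Molybdate-catalysed peroxide oxidation of a sulfide to the sulfone, selective for sulfur over the dienyne and tolerant of the free hydroxyl; it is run before re-silylation because the acidic aqueous medium would endanger a triethylsilyl ether.

Step 11
Reactants: 19 (R)-4-[(3E,5E)-7-(1,3-benzothiazol-2-ylsulfonyl)-3-methylhepta-3,5-dien-1-yn-1-yl]-3,5,5-trimethylcyclohex-3-en-1-ol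
Product: 20 2-{[(2E,4E)-5-methyl-7-((R)-2,6,6-trimethyl-4-(triethylsilyloxy)cyclohex-1-en-1-yl)hepta-2,4-dien-6-yn-1-yl]sulfonyl}-1,3-benzothiazole
Conditions: Et3SiCl, imidazole, DMF, 0 °C to rt
Reagents that add atoms: chlorotriethylsilane, CC[Si](Cl)(CC)CC
Why: Silylation of the secondary alcohol; imidazole is too weak a base to deprotonate the sulfone, and the ether keeps an alkoxide out of the olefination.

Step 12
Reactants: 4 (R)-2,6,6-trimethyl-4-(triethylsilyloxy)cyclohex-1-en-1-yl trifluoromethanesulfonate
Product: 21 methyl (R)-2,6,6-trimethyl-4-(triethylsilyloxy)cyclohex-1-ene-1-carboxylate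
Conditions: CO (1 atm), MeOH, Pd(OAc)2 (divalent palladium precatalyst), PPh3, Et3N, DMF, 60 °C
Reagents that add atoms: carbon monoxide, [C-]#[O+]; methanol, CO
Why: Palladium-catalysed alkoxycarbonylation of an enol triflate (oxidative addition, CO insertion, methanolysis) installs the one-carbon handle on ring A C6.

Step 13
Reactants: 21 methyl (R)-2,6,6-trimethyl-4-(triethylsilyloxy)cyclohex-1-ene-1-carboxylate
Product: 22 [(R)-2,6,6-trimethyl-4-(triethylsilyloxy)cyclohex-1-en-1-yl]methanol
Conditions: iBu2AlH, CH2Cl2, −78 to 0 °C
Reagents that add atoms: none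
Why: Hydride reduction of the hindered conjugated ester at the carbonyl gives the allylic alcohol needed to direct epoxidation.

Step 14
Reactants: 22 [(R)-2,6,6-trimethyl-4-(triethylsilyloxy)cyclohex-1-en-1-yl]methanol
Product: 23 [(1R,4S,6R)-2,2,6-trimethyl-4-(triethylsilyloxy)-7-oxabicyclo[4.1.0]heptan-1-yl]methanol (epoxide anti to the silyloxy group)
Conditions: Ti(OiPr)4 (tetravalent titanium, cat.), D-(−)-diethyl tartrate (cat.), tBuOOH, 4 Å molecular sieves, CH2Cl2, −20 °C
Reagents that add atoms: tert-butyl hydroperoxide, CC(C)(C)OO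
Why: Sharpless asymmetric epoxidation: the titanium tartrate binds the allylic hydroxyl and delivers oxygen to one face of C5=C6, closing the oxirane and setting C5 and C6 together. By the Sharpless mnemonic D-(−)-tartrate selects the face anti to the C3 silyloxy group, and reagent control should override the weak bias of that remote centre.

Step 15
Reactants: 23 [(1R,4S,6R)-2,2,6-trimethyl-4-(triethylsilyloxy)-7-oxabicyclo[4.1.0]heptan-1-yl]methanol
Product: 24 (1S,4S,6R)-2,2,6-trimethyl-4-(triethylsilyloxy)-7-oxabicyclo[4.1.0]heptane-1-carbaldehyde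
Conditions: Pr4N[RuO4] (cat.), N-methylmorpholine N-oxide, 4 Å molecular sieves, CH2Cl2, rt
Reagents that add atoms: none
Why: Ley–Griffith oxidation under neutral conditions spares the epoxide and silyl ether; the aldehyde has no α-hydrogen, so it cannot epimerise (the descriptor at C1 changes by priority only).

Step 16
Reactants: 24 (1S,4S,6R)-2,2,6-trimethyl-4-(triethylsilyloxy)-7-oxabicyclo[4.1.0]heptane-1-carbaldehyde
Product: 25 (1R,4S,6R)-1-ethynyl-2,2,6-trimethyl-4-(triethylsilyloxy)-7-oxabicyclo[4.1.0]heptane
Conditions: dimethyl (1-diazo-2-oxopropyl)phosphonate, K2CO3, MeOH, 0 °C to rt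
Reagents that add atoms: dimethyl (1-diazo-2-oxopropyl)phosphonate, COP(=O)(OC)C(=[N+]=[N-])C(C)=O
Why: Seyferth–Gilbert homologation in the Ohira–Bestmann modification turns the non-enolisable aldehyde into the terminal alkyne under mild methanolic carbonate, which the epoxide and secondary silyl ether tolerate.

Step 17
Reactants: 25 (1R,4S,6R)-1-ethynyl-2,2,6-trimethyl-4-(triethylsilyloxy)-7-oxabicyclo[4.1.0]heptane
Product: 26 tributyl{(E)-2-[(1S,4S,6R)-2,2,6-trimethyl-4-(triethylsilyloxy)-7-oxabicyclo[4.1.0]heptan-1-yl]ethenyl}stannane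
Conditions: Bu3SnH, PdCl2(PPh3)2 (divalent palladium precatalyst, cat.), THF, 0 °C to rt
Reagents that add atoms: tributylstannane, CCCC[SnH](CCCC)CCCC
Why: Palladium-catalysed syn hydrostannation; the quaternary propargylic carbon steers tin to the terminal carbon and gives the E alkenylstannane.

Step 18
Reactants: 27 prop-2-ynoic acid (propiolic acid)
Product: 28 (E)-2,3-dibromoprop-2-enoic acid
Conditions: Br2, CHCl3, 0 °C to rt, dark
Reagents that add atoms: bromine, BrBr
Why: Anti addition of bromine to the alkyne gives the E dibromide, in which the β-bromine is cis to the carboxyl group as the later lactonisation requires.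

Step 19
Reactants: 28 (E)-2,3-dibromoprop-2-enoic acid; 29 (E)-3-methylpent-2-en-4-yn-1-ol
Product: 31 (Z)-3-bromo-5-[(E)-4-hydroxy-2-methylbut-2-en-1-ylidene]furan-2(5H)-one, via bromoenynoic acid 30 (not isolated)
Conditions: PdCl2(PPh3)2 (divalent palladium precatalyst), CuI (monovalent copper), Et3N, MeCN, rt
Reagents that add atoms: none
Why: Sonogashira coupling at the more electrophilic β C–Br bond, then 5-exo-dig anti addition of the cis carboxylate across the new triple bond and protonation, gives the Z ylidenebutenolide in a tandem coupling–lactonisation. The α-bromine is kept for step 20 and the C7=C8 geometry comes unchanged from 29.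

Step 20
Reactants: 31 (Z)-3-bromo-5-[(E)-4-hydroxy-2-methylbut-2-en-1-ylidene]furan-2(5H)-one; 26 tributyl{(E)-2-[(1S,4S,6R)-2,2,6-trimethyl-4-(triethylsilyloxy)-7-oxabicyclo[4.1.0]heptan-1-yl]ethenyl}stannane
Product: 32 (Z)-5-[(E)-4-hydroxy-2-methylbut-2-en-1-ylidene]-3-{(E)-2-[(1S,4S,6R)-2,2,6-trimethyl-4-(triethylsilyloxy)-7-oxabicyclo[4.1.0]heptan-1-yl]ethenyl}furan-2(5H)-one
Conditions: Pd2(dba)3 (zerovalent palladium), AsPh3, N-methylpyrrolidone, rt, dark
Reagents that add atoms: none
Why: Stille coupling of an α-bromobutenolide with an alkenylstannane under neutral conditions, with retention on both partners; at room temperature the tetrasubstituted epoxide should not ionise, since palladium would have to approach a quaternary carbon from the rear.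

Step 21
Reactants: 32 (Z)-5-[(E)-4-hydroxy-2-methylbut-2-en-1-ylidene]-3-{(E)-2-[(1S,4S,6R)-2,2,6-trimethyl-4-(triethylsilyloxy)-7-oxabicyclo[4.1.0]heptan-1-yl]ethenyl}furan-2(5H)-one
Product: 33 (E)-3-methyl-4-[(Z)-5-oxo-4-{(E)-2-[(1S,4S,6R)-2,2,6-trimethyl-4-(triethylsilyloxy)-7-oxabicyclo[4.1.0]heptan-1-yl]ethenyl}furan-2(5H)-ylidene]but-2-enal (ring A butenolide dienal)
Conditions: MnO2, CH2Cl2, rt, dark
Reagents that add atoms: none
Why: Manganese dioxide oxidises only the allylic alcohol and leaves the epoxide, silyl ether and lactone alone; the aldehyde is made just before use.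

Step 22
Reactants: 20 2-{[(2E,4E)-5-methyl-7-((R)-2,6,6-trimethyl-4-(triethylsilyloxy)cyclohex-1-en-1-yl)hepta-2,4-dien-6-yn-1-yl]sulfonyl}-1,3-benzothiazole; 33 (E)-3-methyl-4-[(Z)-5-oxo-4-{(E)-2-[(1S,4S,6R)-2,2,6-trimethyl-4-(triethylsilyloxy)-7-oxabicyclo[4.1.0]heptan-1-yl]ethenyl}furan-2(5H)-ylidene]but-2-enal
Product: 35 bis(triethylsilyl) ether of the target (all-E chain and Z ylidene lactone), via chain C5 Z isomer 34 (not isolated)
Conditions: NaN(SiMe3)2 added last, THF, −78 °C, dark; then benzene, rt, diffuse light
Reagents that add atoms: none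
Why: Julia–Kocienski olefination: the sulfonyl carbanion of 20 adds to the aldehyde of 33, the benzothiazole migrates from sulfur to oxygen (Smiles rearrangement) and SO2 and benzothiazolone are expelled, forming chain C5=C6. Base is added last at low temperature so that the carbanion meets the aldehyde before it can attack the lactone or another sulfone. The mixture rich in 34 is then left in benzene in diffuse light, where the unbranched central double bond should relax to the more stable all-E isomer 35.

Step 23
Reactants: 35 bis(triethylsilyl) ether of the target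
Product: 36 the target, (3S,5R,6S,3′R)-configured C37 epoxy ylidenebutenolide enyne diol
Conditions: Bu4NF, AcOH, THF, 0 °C, dark
Reagents that add atoms: none
Why: Fluoride cleavage of two secondary triethylsilyl ethers; acetic acid buffers the alkoxide and hydroxide that would open the enol lactone, while the medium stays too weakly acidic for the epoxide-to-furanoid rearrangement. No stereocentre or double bond is touched.

## Compound list

1 | (4R,6R)-4-hydroxy-2,2,6-trimethylcyclohexanone (actinol) | C[C@H]1C(=O)C(C)(C)C[C@H](O)C1 | starting material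
2 | (4R,6R)-2,2,6-trimethyl-4-(triethylsilyloxy)cyclohexanone | C[C@H]1C(=O)C(C)(C)C[C@H](O[Si](CC)(CC)CC)C1 | intermediate
3 | lithium (R)-2,6,6-trimethyl-4-(triethylsilyloxy)cyclohex-1-en-1-olate | [Li]OC1=C(C)C[C@@H](O[Si](CC)(CC)CC)CC1(C)C | intermediate
4 | (R)-2,6,6-trimethyl-4-(triethylsilyloxy)cyclohex-1-en-1-yl trifluoromethanesulfonate | O=S(=O)(OC1=C(C)C[C@@H](O[Si](CC)(CC)CC)CC1(C)C)C(F)(F)F | intermediate
5 | 1,4-bis(trimethylsilyl)buta-1,3-diyne | C[Si](C)(C)C#CC#C[Si](C)(C)C | starting material
6 | lithium 4-(trimethylsilyl)buta-1,3-diyn-1-ide | [Li]C#CC#C[Si](C)(C)C | intermediate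
7 | chloro[4-(trimethylsilyl)buta-1,3-diyn-1-yl]zinc | Cl[Zn]C#CC#C[Si](C)(C)C | intermediate
8 | triethyl{[(R)-3,5,5-trimethyl-4-(4-(trimethylsilyl)buta-1,3-diyn-1-yl)cyclohex-3-en-1-yl]oxy}silane | C[Si](C)(C)C#CC#CC1=C(C)C[C@@H](O[Si](CC)(CC)CC)CC1(C)C | intermediate
9 | {[(R)-4-(buta-1,3-diyn-1-yl)-3,5,5-trimethylcyclohex-3-en-1-yl]oxy}triethylsilane (ring B diyne) | C#CC#CC1=C(C)C[C@@H](O[Si](CC)(CC)CC)CC1(C)C | intermediate
10 | prop-2-yn-1-ol (propargyl alcohol) | C#CCO | starting material
11 | triethyl(prop-2-yn-1-yloxy)silane | C#CCO[Si](CC)(CC)CC | intermediate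
12 | chlorobis(cyclopentadienyl)[(E)-3-(triethylsilyloxy)prop-1-en-1-yl]zirconium | Cl[Zr](/C=C/CO[Si](CC)(CC)CC)(C1C=CC=C1)C1C=CC=C1 | intermediate
13 | (E)-triethyl[(3-iodoprop-2-en-1-yl)oxy]silane | I/C=C/CO[Si](CC)(CC)CC | intermediate
14 | trimethylaluminium | C[Al](C)C | starting material
15 | dimethyl{(E)-2-methyl-4-[(R)-2,6,6-trimethyl-4-(triethylsilyloxy)cyclohex-1-en-1-yl]but-1-en-3-yn-1-yl}alane | C[Al](C)/C=C(C)/C#CC1=C(C)C[C@@H](O[Si](CC)(CC)CC)CC1(C)C | intermediate
16 | triethyl{[(R)-3,5,5-trimethyl-4-((3E,5E)-3-methyl-7-(triethylsilyloxy)hepta-3,5-dien-1-yn-1-yl)cyclohex-3-en-1-yl]oxy}silane | CC[Si](CC)(CC)OC/C=C/C=C(C)/C#CC1=C(C)C[C@@H](O[Si](CC)(CC)CC)CC1(C)C | intermediate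
17 | (2E,4E)-7-[(R)-4-hydroxy-2,6,6-trimethylcyclohex-1-en-1-yl]-5-methylhepta-2,4-dien-6-yn-1-ol | OC/C=C/C=C(C)/C#CC1=C(C)C[C@@H](O)CC1(C)C | intermediate
18 | (R)-4-[(3E,5E)-7-(1,3-benzothiazol-2-ylsulfanyl)-3-methylhepta-3,5-dien-1-yn-1-yl]-3,5,5-trimethylcyclohex-3-en-1-ol | S(C/C=C/C=C(C)/C#CC1=C(C)C[C@@H](O)CC1(C)C)c1nc2ccccc2s1 | intermediate
19 | (R)-4-[(3E,5E)-7-(1,3-benzothiazol-2-ylsulfonyl)-3-methylhepta-3,5-dien-1-yn-1-yl]-3,5,5-trimethylcyclohex-3-en-1-ol | O=S(=O)(C/C=C/C=C(C)/C#CC1=C(C)C[C@@H](O)CC1(C)C)c1nc2ccccc2s1 | intermediate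
20 | 2-{[(2E,4E)-5-methyl-7-((R)-2,6,6-trimethyl-4-(triethylsilyloxy)cyclohex-1-en-1-yl)hepta-2,4-dien-6-yn-1-yl]sulfonyl}-1,3-benzothiazole | O=S(=O)(C/C=C/C=C(C)/C#CC1=C(C)C[C@@H](O[Si](CC)(CC)CC)CC1(C)C)c1nc2ccccc2s1 | intermediate
21 | methyl (R)-2,6,6-trimethyl-4-(triethylsilyloxy)cyclohex-1-ene-1-carboxylate | COC(=O)C1=C(C)C[C@@H](O[Si](CC)(CC)CC)CC1(C)C | intermediate
22 | [(R)-2,6,6-trimethyl-4-(triethylsilyloxy)cyclohex-1-en-1-yl]methanol | OCC1=C(C)C[C@@H](O[Si](CC)(CC)CC)CC1(C)C | intermediate
23 | [(1R,4S,6R)-2,2,6-trimethyl-4-(triethylsilyloxy)-7-oxabicyclo[4.1.0]heptan-1-yl]methanol | OC[C@@]12O[C@]1(C)C[C@@H](O[Si](CC)(CC)CC)CC2(C)C | intermediate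
24 | (1S,4S,6R)-2,2,6-trimethyl-4-(triethylsilyloxy)-7-oxabicyclo[4.1.0]heptane-1-carbaldehyde | O=C[C@@]12O[C@]1(C)C[C@@H](O[Si](CC)(CC)CC)CC2(C)C | intermediate
25 | (1R,4S,6R)-1-ethynyl-2,2,6-trimethyl-4-(triethylsilyloxy)-7-oxabicyclo[4.1.0]heptane | C#C[C@@]12O[C@]1(C)C[C@@H](O[Si](CC)(CC)CC)CC2(C)C | intermediate
26 | tributyl{(E)-2-[(1S,4S,6R)-2,2,6-trimethyl-4-(triethylsilyloxy)-7-oxabicyclo[4.1.0]heptan-1-yl]ethenyl}stannane | CCCC[Sn](CCCC)(CCCC)/C=C/[C@@]12O[C@]1(C)C[C@@H](O[Si](CC)(CC)CC)CC2(C)C | intermediate
27 | prop-2-ynoic acid (propiolic acid) | C#CC(=O)O | starting material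
28 | (E)-2,3-dibromoprop-2-enoic acid | OC(=O)/C(Br)=C\Br | intermediate
29 | (E)-3-methylpent-2-en-4-yn-1-ol | C#C/C(C)=C/CO | starting material
30 | (2E,6E)-2-bromo-8-hydroxy-6-methylocta-2,6-dien-4-ynoic acid | OC(=O)/C(Br)=C\C#C/C(C)=C/CO | intermediate
31 | (Z)-3-bromo-5-[(E)-4-hydroxy-2-methylbut-2-en-1-ylidene]furan-2(5H)-one | O=C1O/C(=C\C(C)=C\CO)C=C1Br | intermediate
32 | (Z)-5-[(E)-4-hydroxy-2-methylbut-2-en-1-ylidene]-3-{(E)-2-[(1S,4S,6R)-2,2,6-trimethyl-4-(triethylsilyloxy)-7-oxabicyclo[4.1.0]heptan-1-yl]ethenyl}furan-2(5H)-one | O=C1O/C(=C\C(C)=C\CO)C=C1/C=C/[C@@]12O[C@]1(C)C[C@@H](O[Si](CC)(CC)CC)CC2(C)C | intermediate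
33 | (E)-3-methyl-4-[(Z)-5-oxo-4-{(E)-2-[(1S,4S,6R)-2,2,6-trimethyl-4-(triethylsilyloxy)-7-oxabicyclo[4.1.0]heptan-1-yl]ethenyl}furan-2(5H)-ylidene]but-2-enal | O=C1O/C(=C\C(C)=C\C=O)C=C1/C=C/[C@@]12O[C@]1(C)C[C@@H](O[Si](CC)(CC)CC)CC2(C)C | intermediate
34 | chain C5=C6 Z isomer of 35 (all other alkenes as in 35) | O=C1O/C(=C\C(C)=C\C=C/C=C/C=C(C)/C#CC2=C(C)C[C@@H](O[Si](CC)(CC)CC)CC2(C)C)C=C1/C=C/[C@@]12O[C@]1(C)C[C@@H](O[Si](CC)(CC)CC)CC2(C)C | intermediate
35 | bis(triethylsilyl) ether of the target (all-E chain, Z ylidene lactone, 3S,5R,6S,3′R) | O=C1O/C(=C\C(C)=C\C=C\C=C\C=C(C)\C#CC2=C(C)C[C@@H](O[Si](CC)(CC)CC)CC2(C)C)C=C1/C=C/[C@@]12O[C@]1(C)C[C@@H](O[Si](CC)(CC)CC)CC2(C)C | intermediate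
36 | the target: (3S,5R,6S,3′R) C37 epoxy ylidenebutenolide enyne diol | CC1=C(C#C/C(C)=C/C=C/C=C/C=C(C)/C=C2C=C(/C=C/[C@@]34O[C@]3(C)C[C@@H](O)CC4(C)C)C(=O)O/2)C(C)(C)C[C@H](O)C1 | target

## Step count and least certain steps

Total: 23 steps. Longest linear sequence: 12 steps (1, 2, 12 to 17, 20 to 23, from actinol 1 through ring A). The ring B branch is 11 steps (1 to 4, 7 to 11, 22, 23).

**Step 7 (key step).** The most likely failures are metalation of the acidic diyne C–H in place of addition, oligomerisation of the terminal diyne during the slow zirconium step, a second carbometalation at the ring-bound triple bond, or methyl in place of alkenyl transfer at palladium. The fallback sets out from triflate 4 and enynol 29 and returns at diol 17. It buys the methyl-branched alkene ready-made: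
- Sonogashira coupling of 4 with 29 (Pd(PPh3)4, CuI, iPr2NH, 60 °C) would give (E)-3-methyl-5-[(R)-2,6,6-trimethyl-4-(triethylsilyloxy)cyclohex-1-en-1-yl]pent-2-en-4-yn-1-ol F1.
- MnO2 would oxidise it to the corresponding enynal F2.
- A Horner–Wadsworth–Emmons reaction with triethyl phosphonoacetate would give the E,E ethyl dienynoate F3.
- iBu2AlH would reduce it to the mono-silylated dienynol F4, and acid-catalysed methanolysis would give 17.

This costs four more steps than the key step.

**Step 19.** Oxidative addition may also occur at the α C–Br bond, the acid may close 6-endo to a pyranone, or a second alkyne may couple, so that little of 31 is formed. The fallback uses none of 27 to 30 and returns at bromobutenolide 31; it makes the exocyclic alkene by aldol addition and elimination: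
- Commercial 3-bromofuran-2(5H)-one F5 is silylated (tBuMe2SiOTf, Et3N) to [(3-bromofuran-2-yl)oxy](tert-butyl)dimethylsilane F6.
- A vinylogous Mukaiyama aldol addition (BF3·OEt2, −78 °C) to the known aldehyde (E)-4-(tert-butyldimethylsilyloxy)-2-methylbut-2-enal F7 gives the γ-(hydroxyalkyl)butenolide F8 as a diastereomer mixture.
- Mesylation and base-induced elimination give the Z ylidenebutenolide silyl ether F9, and HF·pyridine frees 31.

**Step 22.** The amide base or the sulfonyl anion may attack the enol lactone, the metalated sulfone may condense with itself, or the Z-to-E equilibration may stop short. The fallback sets out from sulfone 20 and returns at 35; it forms the lactone only after the base-mediated step: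
- MnO2 oxidation of 29 gives (E)-3-methylpent-2-en-4-ynal F10.
- Julia–Kocienski olefination of 20 with it, followed by the same equilibration, gives the ring B all-E tetraenediyne F11.
- Tandem coupling–lactonisation of F11 with acid 28 under the conditions of step 19 gives the polyenyl bromobutenolide F12.
- Stille coupling of F12 with stannane 26 gives 35 under neutral conditions.

**Step 3.** Oxidative addition into the tetrasubstituted triflate may be slow enough for the diynylzinc reagent to homocouple or lose silicon. The fallback sets out from ketone 2 and lithium diynide 6 and returns at 8. Addition of 6 to 2 (THF, −78 °C) gives the tertiary diynyl carbinol F13 as a mixture of carbinol epimers. Dehydration with Ph2S[OC(CF3)2Ph]2 in CH2Cl2 can only remove the C6 hydrogen and gives 8, by a cationic pathway that does not depend on the carbinol configuration.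

## Further compounds

F1 | step 7 | (E)-3-methyl-5-[(R)-2,6,6-trimethyl-4-(triethylsilyloxy)cyclohex-1-en-1-yl]pent-2-en-4-yn-1-ol | OC/C=C(C)/C#CC1=C(C)C[C@@H](O[Si](CC)(CC)CC)CC1(C)C
F2 | step 7 | (E)-3-methyl-5-[(R)-2,6,6-trimethyl-4-(triethylsilyloxy)cyclohex-1-en-1-yl]pent-2-en-4-ynal | O=C/C=C(C)/C#CC1=C(C)C[C@@H](O[Si](CC)(CC)CC)CC1(C)C
F3 | step 7 | ethyl (2E,4E)-5-methyl-7-[(R)-2,6,6-trimethyl-4-(triethylsilyloxy)cyclohex-1-en-1-yl]hepta-2,4-dien-6-ynoate | CCOC(=O)/C=C/C=C(C)/C#CC1=C(C)C[C@@H](O[Si](CC)(CC)CC)CC1(C)C
F4 | step 7 | (2E,4E)-5-methyl-7-[(R)-2,6,6-trimethyl-4-(triethylsilyloxy)cyclohex-1-en-1-yl]hepta-2,4-dien-6-yn-1-ol | OC/C=C/C=C(C)/C#CC1=C(C)C[C@@H](O[Si](CC)(CC)CC)CC1(C)C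
F5 | step 19 | 3-bromofuran-2(5H)-one | O=C1OCC=C1Br
F6 | step 19 | [(3-bromofuran-2-yl)oxy](tert-butyl)dimethylsilane | CC(C)(C)[Si](C)(C)Oc1occc1Br
F7 | step 19 | (E)-4-(tert-butyldimethylsilyloxy)-2-methylbut-2-enal | CC(C)(C)[Si](C)(C)OC/C=C(C)/C=O
F8 | step 19 | 3-bromo-5-[(E)-4-(tert-butyldimethylsilyloxy)-1-hydroxy-2-methylbut-2-en-1-yl]furan-2(5H)-one (diastereomer mixture) | O=C1OC(C(O)/C(C)=C/CO[Si](C)(C)C(C)(C)C)C=C1Br
F9 | step 19 | (Z)-3-bromo-5-[(E)-4-(tert-butyldimethylsilyloxy)-2-methylbut-2-en-1-ylidene]furan-2(5H)-one | O=C1O/C(=C\C(C)=C\CO[Si](C)(C)C(C)(C)C)C=C1Br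
F10 | step 22 | (E)-3-methylpent-2-en-4-ynal | C#C/C(C)=C/C=O
F11 | step 22 | triethyl{[(R)-4-((3E,5E,7E,9E)-3,10-dimethyldodeca-3,5,7,9-tetraene-1,11-diyn-1-yl)-3,5,5-trimethylcyclohex-3-en-1-yl]oxy}silane | C#C/C(C)=C/C=C/C=C/C=C(C)/C#CC1=C(C)C[C@@H](O[Si](CC)(CC)CC)CC1(C)C
F12 | step 22 | (Z)-3-bromo-5-ylidenefuran-2(5H)-one carrying the all-E chain C1–C9 and the ring B silyl ether | O=C1O/C(=C\C(C)=C\C=C\C=C\C=C(C)\C#CC2=C(C)C[C@@H](O[Si](CC)(CC)CC)CC2(C)C)C=C1Br
F13 | step 3 | 2,2,6-trimethyl-4-(triethylsilyloxy)-1-[4-(trimethylsilyl)buta-1,3-diyn-1-yl]cyclohexan-1-ol (both carbinol epimers; ring centres as in 2) | C[C@H]1C(O)(C#CC#C[Si](C)(C)C)C(C)(C)C[C@H](O[Si](CC)(CC)CC)C1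
A1 | alternative 1 | ring A (Z)-β-iodoenone with the silyloxy-terminated side chain | I/C(/C=C/[C@@]12O[C@]1(C)C[C@@H](O[Si](C)(C)C(C)(C)C)CC2(C)C)=C\C(=O)C/C(C)=C/CO[Si](C)(C)C(C)(C)C
A2 | alternative 1 | ring A ylidenebutenolide with silyloxy-terminated diene side chain | O=C1O/C(=C\C(C)=C\CO[Si](C)(C)C(C)(C)C)C=C1/C=C/[C@@]12O[C@]1(C)C[C@@H](O[Si](C)(C)C(C)(C)C)CC2(C)C
A3 | alternative 2 | [(R)-4-(tert-butyldimethylsilyloxy)-2,6,6-trimethylcyclohex-1-en-1-yl]methanol | OCC1=C(C)C[C@@H](O[Si](C)(C)C(C)(C)C)CC1(C)C
A4 | alternative 2 | ring A anti epoxy alcohol, tert-butyldimethylsilyl ether | OC[C@@]12O[C@]1(C)C[C@@H](O[Si](C)(C)C(C)(C)C)CC2(C)C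
A5 | alternative 3 | bis(triethylsilyl) ether of the (3′S,5′R,6′R) allenic tertiary carbinol corresponding to the target | O=C1O/C(=C\C(C)=C\C=C\C=C\C=C(C)\C=[C@@]=C2C(C)(C)C[C@H](O[Si](CC)(CC)CC)C[C@@]2(C)O)C=C1/C=C/[C@@]12O[C@]1(C)C[C@@H](O[Si](CC)(CC)CC)CC2(C)C
A6 | alternative 3 | bis(triethylsilyl) ether of the target (identical with 35) | O=C1O/C(=C\C(C)=C\C=C\C=C\C=C(C)\C#CC2=C(C)C[C@@H](O[Si](CC)(CC)CC)CC2(C)C)C=C1/C=C/[C@@]12O[C@]1(C)C[C@@H](O[Si](CC)(CC)CC)CC2(C)C
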